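The easy step is a division. For the flask I take free monomer charged over initiator charged, 200 units per chain. This is the bench rule, and I use it as the zero of my scale: suppose each initiator gives a pair of radicals and the pair joins into one chain (termination by combination).

| flask | free monomer | protic impurity | initiator | remark | time |
|---|---|---|---|---|---|
| zeta | 0.40 M (fed, over 6.0 min) | 0.080 M | 2 mM | the very flask that is asked about, followed so far |  |
| epsilon | 0.27 M (fed, over 6.0 min) | 0.080 M | 2 mM | run made earlier |  |
| flask | 0.40 M (fed, over 6.0 min) | 0.0800 M | 2.0 mM |  | 20 min |

| run | time / min | monomer in chains / % | free monomer / % |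
|---|---|---|---|
| zeta | 0.500 | 0.7 | 5.0 |
| zeta | 1.00 | 1.1 | 8.1 |
| zeta | 2.50 | 10.1 | 16.0 |
| zeta | 6.00 | 48.1 | 31.6 |
| epsilon | 0.667 | 1.1 | 5.4 |
| epsilon | 1.33 | 3.1 | 8.5 |
| epsilon | 3.00 | 12.8 | 15.2 |
| epsilon | 8.00 | 57.8 | 12.8 |

(scatter of a reading: 0.5 percentage points)

- average number of monomer units in a chain (living and dead chains, two that joined counted as one) at 20 min
- part of the free monomer that has reacted at 20 min

In zeta and epsilon part of the charged monomer does not reach chains, and there the rule needs mending. The ratio of protic impurity to charge is 20.0% in zeta and 29.6% in epsilon. The readings show a gap of the same size within their scatter: neither pool holds 20.3% in zeta at 6.00 min, or 29.4% in epsilon at 8.00 min. So I strike the impurity from the charge.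

My yardstick for the flask is the free monomer left after the impurity, per initiator charged: 160. If a pair makes a chain and the free monomer has reacted to the end, dp is the yardstick divided by the share of initiator spent. The earlier runs do not show the number of chains, so I commit to 160, the value for a share of one, as my lower mark. On c I add nothing.

The forecast says 190 and 97%, with chains “about 1.6 mM from 2 mM initiator with some coupling”. Its dp lies above my mark, and on my scale it means 84.2% of the initiator spent.

The flask gives 449 and 99.9%, so the forecast's dp is low by a factor of 2.36.

    initiator → 2 initiating radical (k = 0.0220 /min)
    free monomer + initiating radical → growing radical + monomer in chains (k = 1.40 × 10⁶ /M/s)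
    free monomer + growing radical → monomer in chains + growing radical, rate k3*[growing radical]*[free monomer] (k = 1.10 × 10⁵ /M/s)
    2 growing radical → dead chain (k = 1.50 × 10⁸ /M/s)
    protic impurity + free monomer → quenched substrate (k = 20.0 /M/min)

At 20.0 min the flask still holds 64% of its initiator, so 35.6% is spent, and the yardstick divided by that share gives 449. The neighbour with 1.0 M of free monomer has a yardstick of 460 and 64% of its initiator left, so the same division gives 1290, and that flask stands at 1290.

(The readings were generated by integration with made-up constants, noise included.)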